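**Retrosynthetic overview**

1. The target is a biaryl-linked dimer of 9-(3,4-dihydroxyphenyl)-1-(2,6-dihydroxyphenyl)nonan-1-one. Catechol ring A is joined through the carbon ortho to its 4-OH, catechol ring B through the carbon ortho to its chain, and each ring carries the same chain C1(=O) to C9 ending in a 2,6-dihydroxybenzoyl ring.
2. Enabling feature: in both chains C9 is the benzylic CH2 on the catechol ring and C7–C8 lies just beyond it. Cutting C7–C8 (as C7=C8) turns each catechol ring into an allylarene and both arms into one and the same alkene, a 1-(2,6-dialkoxyphenyl)oct-7-en-1-one; there is no stereocentre.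
3. Key disconnection: a two-fold olefin cross-metathesis of a 2',5-diallyl-tetramethoxybiphenyl with the octenoyl resorcinol dimethyl ether forms the C7–C8 bond of the ring A chain and, in the same operation, that of the ring B chain. Hydrogenation and global O-demethylation finish the synthesis.
4. The diallylbiaryl comes from two-fold Pd allylation of a dibromide. Both C–Br bonds are set in one double bromination of a Suzuki-derived 2-hydroxybiaryl (the free OH of ring A directs para; ring B reacts para to OMe). The alkene partner is made in one step by acylation of hept-6-enylmagnesium bromide.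
5. No ring is formed in the route; all four benzene rings are bought. Order: biaryl bond, two C–Br bonds, two allyl groups, both chains, deprotection.

Key step: step 6

Remark: the target has no stereocentre and its biaryl axis, flanked by only one OH and one CH2 group, is taken as freely rotating, so no stereocontrol is planned. Half-converted species of two-fold steps are numbered only where one defined compound is expected (4, 8, 14, 15).

**Route**

Step 1
Reactants: 1 2-bromo-6-methoxyphenol; 2 (3,4-dimethoxyphenyl)boronic acid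
Product: 3 3,3',4'-trimethoxy-[1,1'-biphenyl]-2-ol
Conditions: Pd(OAc)2 (2 mol %), SPhos (4 mol %), K3PO4, toluene/H2O, 80 °C
Reagents that add atoms: none
Why: Suzuki–Miyaura coupling, in which the only C–Br bond of 1 adds oxidatively to the electron-rich SPhos–Pd(0) catalyst, the free ortho-phenol is tolerated as its phenoxide and the electron-rich boronic acid 2 transmetalates readily under aqueous phosphate.

Step 2
Reactants: 3 3,3',4'-trimethoxy-[1,1'-biphenyl]-2-ol
Product: 5 2',5-dibromo-3,4',5'-trimethoxy-[1,1'-biphenyl]-2-ol, via para-bromophenol 4 (not isolated)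
Conditions: NBS (2.05 equiv), MeCN, 0 °C to rt, dark
Reagents that add atoms: N-bromosuccinimide, O=C1CCC(=O)N1Br
Why: Electrophilic aromatic bromination (SEAr) at two sites in one operation: the free OH of ring A directs to its only open activated position, the para carbon (both ortho positions carry OMe and aryl), giving 4, and the veratrole ring B then reacts para to its 3'-OMe at the carbon ortho to the biaryl bond, the usual site for 4-substituted veratroles.

Step 3
Reactants: 5 2',5-dibromo-3,4',5'-trimethoxy-[1,1'-biphenyl]-2-ol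
Product: 6 2',5-dibromo-2,3,4',5'-tetramethoxy-1,1'-biphenyl
Conditions: MeI, K2CO3, DMF, 40 °C
Reagents that add atoms: iodomethane, CI
Why: Williamson ether synthesis (SN2 of the phenoxide on MeI), which caps the only free phenol before the Pd chemistry and leaves one kind of protecting group on the core.

Step 4
Reactants: 6 2',5-dibromo-2,3,4',5'-tetramethoxy-1,1'-biphenyl; 7 allylboronic acid pinacol ester (3 equiv)
Product: 9 2',5-diallyl-2,3,4',5'-tetramethoxy-1,1'-biphenyl, via mono-allyl bromide 8 (not isolated)
Conditions: Pd(OAc)2 (5 mol %), SPhos (10 mol %), K3PO4, THF/H2O, 65 °C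
Reagents that add atoms: none
Why: Two-fold Suzuki–Miyaura allylation of aryl bromides with an allylboronate, in which the unhindered ring A C–Br should react first (8) and SPhos is chosen for the electron-rich ortho-aryl C–Br of ring B; with the parent allyl group α/γ selectivity does not arise and the mild temperature limits migration of the double bond into conjugation.

Step 5
Reactants: 10 7-bromohept-1-ene; 11 2,6-dimethoxybenzoyl chloride
Product: 13 1-(2,6-dimethoxyphenyl)oct-7-en-1-one, via Grignard reagent 12 (not isolated)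
Conditions: Mg, THF, rt; then 11, Fe(acac)3 (3 mol %), THF, −78 °C to 0 °C
Reagents that add atoms: none
Why: Grignard formation followed by iron-catalysed acylation with an acid chloride (Fürstner-type ketone synthesis) at low temperature, where the two ortho-OMe groups shield the ketone from a second addition and the remote terminal alkene is inert.

Step 6
Reactants: 9 2',5-diallyl-2,3,4',5'-tetramethoxy-1,1'-biphenyl; 13 1-(2,6-dimethoxyphenyl)oct-7-en-1-one (5 equiv)
Product: 16 (7E,7'E)-9,9'-(2,3,4',5'-tetramethoxy-[1,1'-biphenyl]-2',5-diyl)bis[1-(2,6-dimethoxyphenyl)non-7-en-1-one], via ring-A mono-adduct 14 (not isolated), via ring-B mono-adduct 15 (not isolated)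
Conditions: Hoveyda–Grubbs II (2 × 5 mol %), 1,4-benzoquinone (10 mol %), CH2Cl2, 40 °C, Ar sweep to remove ethene
Reagents that add atoms: none
Why: Olefin cross-metathesis by the Chauvin mechanism: Ru alkylidenes pass through ruthenacyclobutanes by [2+2]/retro-[2+2] steps, so each allyl group of 9 exchanges its =CH2 terminus for the =CH(CH2)5C(O)Ar terminus of 13 with loss of ethene; the first exchange gives 14 and 15, and the second joins each of them, already carrying one complete arm, to another molecule of 13 through the C7=C8 bond of the remaining arm. The closest known reaction type is the cross-metathesis of allylbenzenes such as eugenol derivatives with terminal aliphatic alkenes under second-generation Ru catalysis, here run twice on one substrate. No ring is closed and no stereocentre is formed; both new C7=C8 bonds are expected as E/Z mixtures (mainly E), which is without consequence because step 7 saturates them. The step needs cross- over homo-coupling, reaction of both allyl groups, and no migration of an allyl double bond into conjugation (which would cost one carbon per arm); an excess of the type-I partner 13, whose own homodimer remains a competent partner by secondary metathesis, together with removal of ethene drives both ends to the cross-product, and 1,4-benzoquinone intercepts the Ru–H species responsible for isomerisation. In the substrate, the two allyl groups are unhindered monosubstituted alkenes insulated from the rings by CH2 and cannot close onto each other, since that ring closure would give a nine-membered ring bridging a meta-disposed arene, and the hindered 2,6-dimethoxyaryl ketone and the aryl ethers do not bind the catalyst.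

Step 7
Reactants: 16 (7E,7'E)-9,9'-(2,3,4',5'-tetramethoxy-[1,1'-biphenyl]-2',5-diyl)bis[1-(2,6-dimethoxyphenyl)non-7-en-1-one] (all alkene isomers)
Product: 17 9,9'-(2,3,4',5'-tetramethoxy-[1,1'-biphenyl]-2',5-diyl)bis[1-(2,6-dimethoxyphenyl)nonan-1-one]
Conditions: H2 (1 atm), 10 % Pd/C, EtOAc, rt
Reagents that add atoms: none
Why: Heterogeneous catalytic hydrogenation of two unhindered 1,2-disubstituted alkenes converges all E/Z isomers to one compound, while the aryl methyl ethers are inert and the di-ortho-substituted aryl ketones, twisted out of conjugation, should not be reduced at 1 atm and rt if the reaction is stopped after alkene uptake.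

Step 8
Reactants: 17 9,9'-(2,3,4',5'-tetramethoxy-[1,1'-biphenyl]-2',5-diyl)bis[1-(2,6-dimethoxyphenyl)nonan-1-one]
Product: 18 9,9'-(2,3,4',5'-tetrahydroxy-[1,1'-biphenyl]-2',5-diyl)bis[1-(2,6-dihydroxyphenyl)nonan-1-one] (target)
Conditions: BBr3 (16 equiv), CH2Cl2, −78 °C to rt; then degassed H2O, 0 °C, work-up under Ar
Reagents that add atoms: none
Why: Lewis-acid ether cleavage with BBr3 (O–B complexation, SN2 demethylation by bromide, hydrolysis of the aryl borates), in which the OMe groups ortho to each ketone are cleaved with chelation assistance and the veratrole ethers via cyclic catechol borates, and no other acid-labile group is present.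

**Compound list**

1 | 2-bromo-6-methoxyphenol | COc1cccc(Br)c1O | starting material
2 | (3,4-dimethoxyphenyl)boronic acid | COc1ccc(B(O)O)cc1OC | starting material
3 | 3,3',4'-trimethoxy-[1,1'-biphenyl]-2-ol | COc1cccc(-c2ccc(OC)c(OC)c2)c1O | intermediate
4 | 5-bromo-3,3',4'-trimethoxy-[1,1'-biphenyl]-2-ol (para-bromophenol) | COc1cc(Br)cc(-c2ccc(OC)c(OC)c2)c1O | intermediate (not isolated)
5 | 2',5-dibromo-3,4',5'-trimethoxy-[1,1'-biphenyl]-2-ol | COc1cc(Br)cc(-c2cc(OC)c(OC)cc2Br)c1O | intermediate
6 | 2',5-dibromo-2,3,4',5'-tetramethoxy-1,1'-biphenyl | COc1cc(Br)cc(-c2cc(OC)c(OC)cc2Br)c1OC | intermediate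
7 | allylboronic acid pinacol ester (2-allyl-4,4,5,5-tetramethyl-1,3,2-dioxaborolane) | C=CCB1OC(C)(C)C(C)(C)O1 | starting material
8 | 5-allyl-2'-bromo-2,3,4',5'-tetramethoxy-1,1'-biphenyl (mono-allyl bromide) | C=CCc1cc(OC)c(OC)c(-c2cc(OC)c(OC)cc2Br)c1 | intermediate (not isolated)
9 | 2',5-diallyl-2,3,4',5'-tetramethoxy-1,1'-biphenyl | C=CCc1cc(OC)c(OC)c(-c2cc(OC)c(OC)cc2CC=C)c1 | intermediate
10 | 7-bromohept-1-ene | C=CCCCCCBr | starting material
11 | 2,6-dimethoxybenzoyl chloride | COc1cccc(OC)c1C(=O)Cl | starting material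
12 | hept-6-en-1-ylmagnesium bromide (Grignard reagent) | C=CCCCCC[Mg]Br | intermediate (not isolated)
13 | 1-(2,6-dimethoxyphenyl)oct-7-en-1-one | C=CCCCCCC(=O)c1c(OC)cccc1OC | intermediate
14 | (E)-9-(2'-allyl-4',5,5',6-tetramethoxy-[1,1'-biphenyl]-3-yl)-1-(2,6-dimethoxyphenyl)non-7-en-1-one (ring-A mono-adduct; E drawn) | O=C(CCCCC/C=C/Cc1cc(OC)c(OC)c(-c2cc(OC)c(OC)cc2CC=C)c1)c1c(OC)cccc1OC | intermediate (not isolated)
15 | (E)-9-(5'-allyl-2',3',4,5-tetramethoxy-[1,1'-biphenyl]-2-yl)-1-(2,6-dimethoxyphenyl)non-7-en-1-one (ring-B mono-adduct; E drawn) | C=CCc1cc(OC)c(OC)c(-c2cc(OC)c(OC)cc2C/C=C/CCCCCC(=O)c2c(OC)cccc2OC)c1 | intermediate (not isolated)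
16 | (7E,7'E)-9,9'-(2,3,4',5'-tetramethoxy-[1,1'-biphenyl]-2',5-diyl)bis[1-(2,6-dimethoxyphenyl)non-7-en-1-one] (E/Z mixture expected; E,E drawn) | O=C(CCCCC/C=C/Cc1cc(OC)c(OC)c(-c2cc(OC)c(OC)cc2C/C=C/CCCCCC(=O)c2c(OC)cccc2OC)c1)c1c(OC)cccc1OC | intermediate
17 | 9,9'-(2,3,4',5'-tetramethoxy-[1,1'-biphenyl]-2',5-diyl)bis[1-(2,6-dimethoxyphenyl)nonan-1-one] | O=C(CCCCCCCCc1cc(OC)c(OC)c(-c2cc(OC)c(OC)cc2CCCCCCCCC(=O)c2c(OC)cccc2OC)c1)c1c(OC)cccc1OC | intermediate
18 | 9,9'-(2,3,4',5'-tetrahydroxy-[1,1'-biphenyl]-2',5-diyl)bis[1-(2,6-dihydroxyphenyl)nonan-1-one] | O=C(CCCCCCCCc1cc(O)c(O)c(-c2cc(O)c(O)cc2CCCCCCCCC(=O)c2c(O)cccc2O)c1)c1c(O)cccc1O | target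

**Step count**

Total steps: 8. Longest linear sequence: 7 (steps 1, 2, 3, 4, 6, 7, 8); step 5 is a one-step branch.

**Steps most likely to fail**

Step 6. What may go wrong: homo-coupling of either partner competing with the cross-reaction, stalling after only one of the two exchanges, and Ru–H-mediated migration of an allyl double bond into conjugation followed by metathesis, which would shorten an arm by one carbon. The fallback sets out from 9 and 13 and comes back to the route at 17; it makes the same two C7=C8 bonds by a two-fold Wittig olefination. Oxidative cleavage of both allyl groups of 9 (OsO4 cat., NaIO4, 2,6-lutidine, dioxane/H2O) should give the dialdehyde 2,2'-(2,3,4',5'-tetramethoxy-[1,1'-biphenyl]-2',5-diyl)diacetaldehyde F1. After work-up the crude F1 is reduced (NaBH4, MeOH, 0 °C) to the diol 2,2'-(2,3,4',5'-tetramethoxy-[1,1'-biphenyl]-2',5-diyl)di(ethan-1-ol) F2. Appel bromination (CBr4, PPh3, CH2Cl2) should give 2',5-bis(2-bromoethyl)-2,3,4',5'-tetramethoxy-1,1'-biphenyl F3, and heating with PPh3 (MeCN, reflux) the bis(triphenylphosphonium) dibromide F4. The same oxidative cleavage applied to 13 should give 7-(2,6-dimethoxyphenyl)-7-oxoheptanal F5, whose hindered aryl ketone does not compete with the aldehyde. Double deprotonation of F4 (NaHMDS, THF, −78 °C) and addition of F5 should give the (7Z,7'Z) isomer of 16 F6, which is hydrogenated under the conditions of step 7 to 17.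

Step 8. What may go wrong: incomplete cleavage of some of the eight methyl ethers and oxidative degradation of the catechol rings during the acidic work-up of a polyphenol. The fallback sets out from 9 and 13 and comes back to the route at 18. It moves the demethylation to the two small building blocks and carries benzyl ethers through the key step, so that one hydrogenation both saturates the alkenes and frees all eight phenols. Treatment of 9 with BBr3 (CH2Cl2, −78 to 0 °C, conditions under which allyl groups on biphenols are known to survive) should give 2',5-diallyl-[1,1'-biphenyl]-2,3,4',5'-tetrol F7, and benzylation (BnBr, K2CO3, DMF) 2',5-diallyl-2,3,4',5'-tetrakis(benzyloxy)-1,1'-biphenyl F8. In the same way 13 should give 1-(2,6-dihydroxyphenyl)oct-7-en-1-one F9 and then 1-[2,6-bis(benzyloxy)phenyl]oct-7-en-1-one F10. Two-fold cross-metathesis of F8 with F10 under the conditions of step 6 should give the octabenzyl bis-alkene (7E,7'E)-9,9'-[2,3,4',5'-tetrakis(benzyloxy)-[1,1'-biphenyl]-2',5-diyl]bis{1-[2,6-bis(benzyloxy)phenyl]non-7-en-1-one} F11. Hydrogenation with hydrogenolysis (H2, Pd/C, EtOAc/MeOH, rt) then leads directly to 18.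

Step 2. What may go wrong: the still electron-rich bromophenol ring competing for the second equivalent of NBS (ipso attack, over-bromination), so that ring B is brominated incompletely or unselectively. The fallback sets out from 2, with commercial 4-bromo-2-methoxyphenol (COc1cc(Br)ccc1O) in place of 1, and comes back to the route at 6; the ring A bromine is bought with the starting material and ring B is brominated only after all oxygens are methylated. Ortho-iodination of 4-bromo-2-methoxyphenol (NIS, TsOH cat., MeCN, rt) should give 4-bromo-2-iodo-6-methoxyphenol F12, and methylation (MeI, K2CO3, DMF) 5-bromo-1-iodo-2,3-dimethoxybenzene F13. Iodide-selective Suzuki–Miyaura coupling with 2 (Pd(PPh3)4, K2CO3, DME/H2O, 60 °C) should give 5-bromo-2,3,3',4'-tetramethoxy-1,1'-biphenyl F14. One equivalent of NBS (MeCN, rt) should then brominate ring B para to its 3'-OMe to give 6.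

**Further compounds**

F1 | step 6 | 2,2'-(2,3,4',5'-tetramethoxy-[1,1'-biphenyl]-2',5-diyl)diacetaldehyde | O=CCc1cc(OC)c(OC)c(-c2cc(OC)c(OC)cc2CC=O)c1
F2 | step 6 | 2,2'-(2,3,4',5'-tetramethoxy-[1,1'-biphenyl]-2',5-diyl)di(ethan-1-ol) | OCCc1cc(OC)c(OC)c(-c2cc(OC)c(OC)cc2CCO)c1
F3 | step 6 | 2',5-bis(2-bromoethyl)-2,3,4',5'-tetramethoxy-1,1'-biphenyl | BrCCc1cc(OC)c(OC)c(-c2cc(OC)c(OC)cc2CCBr)c1
F4 | step 6 | [(2,3,4',5'-tetramethoxy-[1,1'-biphenyl]-2',5-diyl)di(ethane-2,1-diyl)]bis(triphenylphosphonium) dibromide | [Br-].[Br-].COc1cc(CC[P+](c2ccccc2)(c2ccccc2)c2ccccc2)cc(-c2cc(OC)c(OC)cc2CC[P+](c2ccccc2)(c2ccccc2)c2ccccc2)c1OC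
F5 | step 6 | 7-(2,6-dimethoxyphenyl)-7-oxoheptanal | O=CCCCCCC(=O)c1c(OC)cccc1OC
F6 | step 6 | (7Z,7'Z)-9,9'-(2,3,4',5'-tetramethoxy-[1,1'-biphenyl]-2',5-diyl)bis[1-(2,6-dimethoxyphenyl)non-7-en-1-one] | O=C(CCCCC/C=C\Cc1cc(OC)c(OC)c(-c2cc(OC)c(OC)cc2C/C=C\CCCCCC(=O)c2c(OC)cccc2OC)c1)c1c(OC)cccc1OC
F7 | step 8 | 2',5-diallyl-[1,1'-biphenyl]-2,3,4',5'-tetrol | C=CCc1cc(O)c(O)c(-c2cc(O)c(O)cc2CC=C)c1
F8 | step 8 | 2',5-diallyl-2,3,4',5'-tetrakis(benzyloxy)-1,1'-biphenyl | C=CCc1cc(OCc2ccccc2)c(OCc2ccccc2)c(-c2cc(OCc3ccccc3)c(OCc3ccccc3)cc2CC=C)c1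
F9 | step 8 | 1-(2,6-dihydroxyphenyl)oct-7-en-1-one | C=CCCCCCC(=O)c1c(O)cccc1O
F10 | step 8 | 1-[2,6-bis(benzyloxy)phenyl]oct-7-en-1-one | C=CCCCCCC(=O)c1c(OCc2ccccc2)cccc1OCc1ccccc1
F11 | step 8 | (7E,7'E)-9,9'-[2,3,4',5'-tetrakis(benzyloxy)-[1,1'-biphenyl]-2',5-diyl]bis{1-[2,6-bis(benzyloxy)phenyl]non-7-en-1-one} | O=C(CCCCC/C=C/Cc1cc(OCc2ccccc2)c(OCc2ccccc2)c(-c2cc(OCc3ccccc3)c(OCc3ccccc3)cc2C/C=C/CCCCCC(=O)c2c(OCc3ccccc3)cccc2OCc2ccccc2)c1)c1c(OCc2ccccc2)cccc1OCc1ccccc1
F12 | step 2 | 4-bromo-2-iodo-6-methoxyphenol | COc1cc(Br)cc(I)c1O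
F13 | step 2 | 5-bromo-1-iodo-2,3-dimethoxybenzene | COc1cc(Br)cc(I)c1OC
F14 | step 2 | 5-bromo-2,3,3',4'-tetramethoxy-1,1'-biphenyl | COc1cc(Br)cc(-c2ccc(OC)c(OC)c2)c1OC
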